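**Retrosynthetic overview**

1. Target 22 ⇐ 21 (methanolysis of aryl acetate and TMS ether) ⇐ ring diene 19 + tiglic acid 20: the C10–O bond is made last by a 1,4-hydroacyloxylation of the diene (key step, new).
2. 19 ⇐ diol 16 (C6–O acylation, C4–O silylation) ⇐ 15: seven-membered ring by diene–ene ring-closing metathesis (C9=C10).
3. 15 ⇐ β-hydroxy ketone 13 (chelation-controlled reduction sets C6) ⇐ aldehyde 7 + isoprene 8 ⇐ enal 5 (conjugate vinyl addition sets the quaternary C1).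
4. 5 ⇐ (S)-terpinen-4-ol 1: ozonolysis/aldol ring contraction; the C4 tertiary carbinol comes from the chiral pool.
5. Ring order: cyclopentane first (step 2), cycloheptene second (step 7).

Atom labels below use daucane numbering: C1 quaternary (CH3-15), C4 carbinol (isopropyl), C5 ring-fusion CH, C6 aroyloxy carbon, C8 (CH3-14)=C9, C10 tigloyloxy carbon. The target is (1R,4R,5S,6R,10R) and cis-fused (CH3-15 and H-5 on the same face).

Assumption: (S)-(+)-terpinen-4-ol is used at ≥98% ee (checked by chiral GC before use), because no later step can raise the ee.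

**Route**

Step 1
Reactants: 1 (S)-(+)-terpinen-4-ol
Product: 2 trimethyl{[(1S)-4-methyl-1-(propan-2-yl)cyclohex-3-en-1-yl]oxy}silane
Conditions: TMSCl, imidazole, DMF, 0 °C → rt
Reagents that add atoms: trimethylsilyl chloride, C[Si](C)(C)Cl
Why: O-silylation of the tertiary alcohol masks the C4 oxygen so that it cannot be lost by E1cB elimination or retro-aldol in steps 2–5; the chiral-pool stereocentre is untouched.

Step 2
Reactants: 2 trimethyl{[(1S)-4-methyl-1-(propan-2-yl)cyclohex-3-en-1-yl]oxy}silane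
Product: 5 (5R)-2-methyl-5-(propan-2-yl)-5-[(trimethylsilyl)oxy]cyclopent-1-ene-1-carbaldehyde, via ozonide 3 (not isolated), via keto-aldehyde 4 (not isolated)
Conditions: O3, CH2Cl2, −78 °C; PPh3, → rt; then piperidine (20 mol %), AcOH (20 mol %), 40 °C
Reagents that add atoms: ozone, [O-][O+]=O
Why: Ozonolysis of the only C=C followed by amine-catalysed (enamine) intramolecular aldol condensation, in which the aldehyde α-carbon attacks the methyl ketone and only the new unprotected tertiary aldol hydroxyl is eliminated, gives the tetrasubstituted enal without touching C4.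

Step 3
Reactants: 5 (5R)-2-methyl-5-(propan-2-yl)-5-[(trimethylsilyl)oxy]cyclopent-1-ene-1-carbaldehyde
Product: 7 (1R,2S,5R)-2-ethenyl-2-methyl-5-(propan-2-yl)-5-[(trimethylsilyl)oxy]cyclopentane-1-carbaldehyde, via silyl enol ether 6 (not isolated)
Conditions: CH2=CHMgBr, CuBr·SMe2 (10 mol %), TMSCl, THF, −78 → −40 °C; then 10% aq. citric acid, THF, 0 °C
Reagents that add atoms: vinylmagnesium bromide, C=C[Mg]Br
Why: Copper-catalysed, TMSCl-accelerated conjugate addition puts vinyl on the β-carbon anti to the bulky isopropyl group of the adjacent quaternary C4 (syn to the small silyloxy oxygen), setting quaternary C1; mild hydrolysis of the enol ether leaves CHO trans to isopropyl (C5 is finally fixed in step 5).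

Step 4
Reactants: 7 (1R,2S,5R)-2-ethenyl-2-methyl-5-(propan-2-yl)-5-[(trimethylsilyl)oxy]cyclopentane-1-carbaldehyde; 8 isoprene
Product: 11 1-[(1S,2S,5R)-2-ethenyl-2-methyl-5-(propan-2-yl)-5-(trimethylsilyloxy)cyclopentyl]-3-methylidenepent-4-en-1-ol (both carbinol epimers), via isoprenylpotassium 9 (not isolated), via isoprenylmagnesium bromide 10 (not isolated)
Conditions: 8, 2,2,6,6-tetramethylpiperidine (TMPH), n-BuLi, KOtBu, THF, −78 → −60 °C; MgBr2; then 7, −78 °C; aq. NH4Cl
Reagents that add atoms: none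
Why: 1,2-Addition of the allyl-type organomagnesium reagent from metalated isoprene (its two CH2 termini are equivalent) installs C7, C8, C9 and C14 as a 2-substituted butadiene; the new carbinol centre is uncontrolled and is erased in step 5.

Step 5
Reactants: 11 1-[(1S,2S,5R)-2-ethenyl-2-methyl-5-(propan-2-yl)-5-(trimethylsilyloxy)cyclopentyl]-3-methylidenepent-4-en-1-ol
Product: 13 1-[(1R,2S,5R)-2-ethenyl-5-hydroxy-2-methyl-5-(propan-2-yl)cyclopentyl]-3-methylidenepent-4-en-1-one, via silyloxy ketone 12 (not isolated)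
Conditions: Dess–Martin periodinane, CH2Cl2, 0 °C → rt; then 1 M HCl, THF, 0 °C
Reagents that add atoms: none
Why: Dess–Martin oxidation of the secondary alcohol, then acid hydrolysis of the tertiary TMS ether, which also equilibrates the epimerisable C5 to the hydrogen-bonded cis β-hydroxy ketone (acyl trans to isopropyl), fixing C5.

Step 6
Reactants: 13 1-[(1R,2S,5R)-2-ethenyl-5-hydroxy-2-methyl-5-(propan-2-yl)cyclopentyl]-3-methylidenepent-4-en-1-one
Product: 15 (1R)-1-[(1S,2S,5R)-2-ethenyl-5-hydroxy-2-methyl-5-(propan-2-yl)cyclopentyl]-3-methylidenepent-4-en-1-ol, via boron chelate 14 (not isolated)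
Conditions: Et2BOMe, THF/MeOH (4:1), −78 °C; NaBH4, −78 °C; AcOH; MeOH co-evaporation
Reagents that add atoms: none
Why: Narasaka–Prasad reduction, in which the diethylboron chelate holds the carbonyl syn to the C4 oxygen and external hydride attacks the open face away from the cis vinyl group on C1, gives the syn-1,3-diol and sets C6 as R.

Step 7
Reactants: 15 (1R)-1-[(1S,2S,5R)-2-ethenyl-5-hydroxy-2-methyl-5-(propan-2-yl)cyclopentyl]-3-methylidenepent-4-en-1-ol
Product: 16 (3R,3aS,4R,8aS)-8a-methyl-6-methylidene-3-(propan-2-yl)-1,2,3,3a,4,5,6,8a-octahydroazulene-3,4-diol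
Conditions: second-generation Hoveyda–Grubbs catalyst, RuCl2(H2IMes)(=CH–C6H4-2-OiPr) (5 mol %), CH2Cl2 (2 mM), 40 °C
Reagents that add atoms: none
Why: Diene–ene ring-closing metathesis, in which the catalyst loads on the monosubstituted terminus of the butadiene and closes onto the vinyl group at C1, forms the cis C9=C10 bond of the seven-membered ring and leaves the 1,1-disubstituted C8=CH2 intact; the cis ring fusion is already fixed at C1 and C5.

Step 8
Reactants: 16 (3R,3aS,4R,8aS)-8a-methyl-6-methylidene-3-(propan-2-yl)-1,2,3,3a,4,5,6,8a-octahydroazulene-3,4-diol; 17 4-(acetyloxy)benzoyl chloride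
Product: 19 (3R,3aS,4R,8aS)-8a-methyl-6-methylidene-3-(propan-2-yl)-3-[(trimethylsilyl)oxy]-1,2,3,3a,4,5,6,8a-octahydroazulen-4-yl 4-(acetyloxy)benzoate, via hydroxy ester 18 (not isolated)
Conditions: 17, 2,6-lutidine, DMAP (5 mol %), CH2Cl2, 0 °C → rt; then TMSOTf, −78 → 0 °C
Reagents that add atoms: trimethylsilyl trifluoromethanesulfonate, C[Si](C)(C)OS(=O)(=O)C(F)(F)F
Why: Acylation is selective for the only secondary hydroxyl (C6), and the tertiary C4 hydroxyl is then silylated by TMSOTf/lutidine so that it cannot trap the allyl cation of step 9; no stereocentre is affected.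

Step 9
Reactants: 19 (3R,3aS,4R,8aS)-8a-methyl-6-methylidene-3-(propan-2-yl)-3-[(trimethylsilyl)oxy]-1,2,3,3a,4,5,6,8a-octahydroazulen-4-yl 4-(acetyloxy)benzoate; 20 tiglic acid
Product: 21 (3R,3aS,4R,8R,8aR)-6,8a-dimethyl-8-{[(2E)-2-methylbut-2-enoyl]oxy}-3-(propan-2-yl)-3-[(trimethylsilyl)oxy]-1,2,3,3a,4,5,8,8a-octahydroazulen-4-yl 4-(acetyloxy)benzoate
Conditions: 20 (3 equiv), [N,N′-bis(3,5-di-tert-butylsalicylidene)cyclohexane-1,2-diaminato]cobalt, Co(C36H52N2O2), divalent cobalt (5 mol %), 1-fluoro-2,4,6-trimethylpyridinium triflate, PhSiH3, PhCF3, 0 °C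
Reagents that add atoms: none
Why: Proposed new method: a trivalent cobalt hydride (from the divalent salen complex, the N–F oxidant and PhSiH3) transfers H• to the exocyclic CH2 (C14) of the s-trans diene to give the C8–C9–C10 allyl radical, radical–polar crossover through a tetravalent allylcobalt gives the allyl cation, and tiglate captures it at the secondary terminus C10 (giving the more stable trisubstituted 8,9-alkene, whereas a tertiary C8 ester would re-ionise) from the convex β-face, anti to the syn-1,3 silyloxy group on C4 and the α-aroyloxy group on C6, which sets C10 as R; the closest known reaction type is cobalt–salen MHAT Markovnikov hydroalkoxylation and hydroacyloxylation of simple alkenes, which has not been shown as a 1,4-addition of a carboxylic acid to a cyclic 2-substituted 1,3-diene.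

Step 10
Reactants: 21 (3R,3aS,4R,8R,8aR)-6,8a-dimethyl-8-{[(2E)-2-methylbut-2-enoyl]oxy}-3-(propan-2-yl)-3-[(trimethylsilyl)oxy]-1,2,3,3a,4,5,8,8a-octahydroazulen-4-yl 4-(acetyloxy)benzoate
Product: 22 (3R,3aS,4R,8R,8aR)-3-hydroxy-6,8a-dimethyl-8-{[(2E)-2-methylbut-2-enoyl]oxy}-3-(propan-2-yl)-1,2,3,3a,4,5,8,8a-octahydroazulen-4-yl 4-hydroxybenzoate
Conditions: K2CO3 (0.3 equiv), MeOH, 0 °C → rt
Reagents that add atoms: none
Why: Base-catalysed methanolysis cleaves the phenolic acetate and the tertiary TMS ether, while the aryl ester (deactivated as its phenoxide) and the hindered allylic tiglate survive; no stereocentre is touched.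

**Compound list**

1 | (S)-(+)-terpinen-4-ol, (1S)-4-methyl-1-(propan-2-yl)cyclohex-3-en-1-ol | CC1=CC[C@](O)(C(C)C)CC1 | starting material
2 | trimethyl{[(1S)-4-methyl-1-(propan-2-yl)cyclohex-3-en-1-yl]oxy}silane | CC1=CC[C@](O[Si](C)(C)C)(C(C)C)CC1 | intermediate
3 | ozonide of 2, 1-methyl-4-(propan-2-yl)-4-[(trimethylsilyl)oxy]-7,8,9-trioxabicyclo[4.2.1]nonane (C4 as in 2; bridgehead diastereomers) | CC12CC[C@@](O[Si](C)(C)C)(C(C)C)CC(OO1)O2 | intermediate
4 | (3S)-6-oxo-3-(propan-2-yl)-3-[(trimethylsilyl)oxy]heptanal | CC(=O)CC[C@@](O[Si](C)(C)C)(C(C)C)CC=O | intermediate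
5 | (5R)-2-methyl-5-(propan-2-yl)-5-[(trimethylsilyl)oxy]cyclopent-1-ene-1-carbaldehyde | CC1=C(C=O)[C@](O[Si](C)(C)C)(C(C)C)CC1 | intermediate
6 | trimethyl({[(2S,5R)-2-ethenyl-2-methyl-5-(propan-2-yl)-5-(trimethylsilyloxy)cyclopentylidene]methoxy})silane (E/Z mixture) | C=C[C@]1(C)CC[C@@](O[Si](C)(C)C)(C(C)C)C1=CO[Si](C)(C)C | intermediate
7 | (1R,2S,5R)-2-ethenyl-2-methyl-5-(propan-2-yl)-5-[(trimethylsilyl)oxy]cyclopentane-1-carbaldehyde | C=C[C@]1(C)CC[C@@](O[Si](C)(C)C)(C(C)C)[C@@H]1C=O | intermediate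
8 | isoprene, 2-methylbuta-1,3-diene | C=CC(C)=C | starting material
9 | (2-methylidenebut-3-en-1-yl)potassium | [K]CC(=C)C=C | intermediate
10 | (2-methylidenebut-3-en-1-yl)magnesium bromide | Br[Mg]CC(=C)C=C | intermediate
11 | 1-[(1S,2S,5R)-2-ethenyl-2-methyl-5-(propan-2-yl)-5-(trimethylsilyloxy)cyclopentyl]-3-methylidenepent-4-en-1-ol (both carbinol epimers) | C=C[C@]1(C)CC[C@@](O[Si](C)(C)C)(C(C)C)[C@@H]1C(O)CC(=C)C=C | intermediate
12 | 1-[(1R,2S,5R)-2-ethenyl-2-methyl-5-(propan-2-yl)-5-(trimethylsilyloxy)cyclopentyl]-3-methylidenepent-4-en-1-one | C=C[C@]1(C)CC[C@@](O[Si](C)(C)C)(C(C)C)[C@@H]1C(=O)CC(=C)C=C | intermediate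
13 | 1-[(1R,2S,5R)-2-ethenyl-5-hydroxy-2-methyl-5-(propan-2-yl)cyclopentyl]-3-methylidenepent-4-en-1-one | C=C[C@]1(C)CC[C@@](O)(C(C)C)[C@@H]1C(=O)CC(=C)C=C | intermediate
14 | O-diethylboryl derivative (boron chelate) of 13 | C=C[C@]1(C)CC[C@@](OB(CC)CC)(C(C)C)[C@@H]1C(=O)CC(=C)C=C | intermediate
15 | (1R)-1-[(1S,2S,5R)-2-ethenyl-5-hydroxy-2-methyl-5-(propan-2-yl)cyclopentyl]-3-methylidenepent-4-en-1-ol | C=C[C@]1(C)CC[C@@](O)(C(C)C)[C@@H]1[C@H](O)CC(=C)C=C | intermediate
16 | (3R,3aS,4R,8aS)-8a-methyl-6-methylidene-3-(propan-2-yl)-1,2,3,3a,4,5,6,8a-octahydroazulene-3,4-diol | C=C1C=C[C@]2(C)CC[C@@](O)(C(C)C)[C@@H]2[C@H](O)C1 | intermediate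
17 | 4-(acetyloxy)benzoyl chloride | CC(=O)Oc1ccc(cc1)C(Cl)=O | starting material
18 | (3R,3aS,4R,8aS)-3-hydroxy-8a-methyl-6-methylidene-3-(propan-2-yl)-1,2,3,3a,4,5,6,8a-octahydroazulen-4-yl 4-(acetyloxy)benzoate | C=C1C=C[C@]2(C)CC[C@@](O)(C(C)C)[C@@H]2[C@H](OC(=O)c3ccc(OC(C)=O)cc3)C1 | intermediate
19 | (3R,3aS,4R,8aS)-8a-methyl-6-methylidene-3-(propan-2-yl)-3-[(trimethylsilyl)oxy]-1,2,3,3a,4,5,6,8a-octahydroazulen-4-yl 4-(acetyloxy)benzoate | C=C1C=C[C@]2(C)CC[C@@](O[Si](C)(C)C)(C(C)C)[C@@H]2[C@H](OC(=O)c3ccc(OC(C)=O)cc3)C1 | intermediate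
20 | tiglic acid, (2E)-2-methylbut-2-enoic acid | C/C=C(\C)C(=O)O | starting material
21 | (3R,3aS,4R,8R,8aR)-6,8a-dimethyl-8-{[(2E)-2-methylbut-2-enoyl]oxy}-3-(propan-2-yl)-3-[(trimethylsilyl)oxy]-1,2,3,3a,4,5,8,8a-octahydroazulen-4-yl 4-(acetyloxy)benzoate | C/C=C(\C)C(=O)O[C@@H]1C=C(C)C[C@@H](OC(=O)c2ccc(OC(C)=O)cc2)[C@@H]2[C@@]1(C)CC[C@@]2(O[Si](C)(C)C)C(C)C | intermediate
22 | (3R,3aS,4R,8R,8aR)-3-hydroxy-6,8a-dimethyl-8-{[(2E)-2-methylbut-2-enoyl]oxy}-3-(propan-2-yl)-1,2,3,3a,4,5,8,8a-octahydroazulen-4-yl 4-hydroxybenzoate | C/C=C(\C)C(=O)O[C@@H]1C=C(C)C[C@@H](OC(=O)c2ccc(O)cc2)[C@@H]2[C@@]1(C)CC[C@@]2(O)C(C)C | target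

**Step count and risks**

Total step count: 10. Longest linear sequence: 10 steps (1 → 22).

The three steps most likely to fail:

Step 9 (the new 1,4-hydroacyloxylation) is the least certain. The cation may be trapped at the tertiary C8 terminus or lose a proton to a triene. Tiglate may enter from the α-face, or the C4 silyloxy oxygen may close a 4,10-ether. The cobalt hydride may also reduce some tiglic acid. The fallback uses only known reactions and sets out from hydroxy ester 18, isolated by stopping step 8 before the silylation. Lemieux–Johnson cleavage of the exocyclic methylene (OsO4 cat., NaIO4, 2,6-lutidine, dioxane–water) gives the 6-oxo hydroxy ester F6. MeMgBr/CeCl3 (THF, −78 °C) adds 1,2 to give the tertiary allylic alcohol F7. Pyridinium chlorochromate, (C5H5NH)[CrO3Cl], in CH2Cl2 effects the Dauben-type oxidative 1,3-transposition to the 8-oxo enone F8. Evans–Saksena reduction with Me4NBH(OAc)3 (MeCN/AcOH, −30 °C) delivers hydride from the syn-1,3 C4 hydroxyl to the α-face of the C10 carbonyl and gives the 10β-alcohol F9. Yamaguchi esterification with tiglic acid 20 (2,4,6-trichlorobenzoyl chloride, Et3N, DMAP) acylates only the secondary allylic hydroxyl and gives the free-hydroxyl tiglate F10. K2CO3 in MeOH then removes the phenolic acetate, and the route is rejoined at the target 22.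

Step 7 (ring-closing metathesis) may stall because the vinyl group sits on a quaternary carbon and the free 1,3-diol can chelate ruthenium. The 1,1-disubstituted C8=CH2 could also close a six-membered ring instead. The fallback sets out from diol 15 and comes back at 16. The syn-1,3-diol is tied up with 2,2-dimethoxypropane and PPTS as the acetonide of the acyclic diol F4, which removes the chelating hydroxyls and gears the C7 chain toward the vinyl group. Metathesis with the same ruthenium catalyst gives the acetonide of the ring diene F5, and aqueous acetic acid (THF, 40 °C) releases 16.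

Step 3 (conjugate vinyl addition to the tetrasubstituted enal) may be diverted to 1,2-addition at the unhindered formyl group, or give poor facial control. The fallback reverses the order of the two C–C bond formations; it sets out from enal 5 and comes back at 13. Isoprenylmagnesium bromide 10 (made from isoprene 8 as in step 4) adds to 5 to give the dienyl carbinol F1. Dess–Martin oxidation gives the acylcyclopentene enone F2, whose ketone resists 1,2-attack. CH2=CHMgBr with CuBr·SMe2 (cat.) and TMSCl then gives the bis-silyl enol ether F3. Hydrolysis with 1 M HCl in THF removes both silyl groups and equilibrates C5, giving 13.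

Further compounds

F1 | step 3 | 1-[(5R)-2-methyl-5-(propan-2-yl)-5-(trimethylsilyloxy)cyclopent-1-en-1-yl]-3-methylidenepent-4-en-1-ol (carbinol epimers) | CC1=C(C(O)CC(=C)C=C)[C@](O[Si](C)(C)C)(C(C)C)CC1
F2 | step 3 | 1-[(5R)-2-methyl-5-(propan-2-yl)-5-(trimethylsilyloxy)cyclopent-1-en-1-yl]-3-methylidenepent-4-en-1-one | CC1=C(C(=O)CC(=C)C=C)[C@](O[Si](C)(C)C)(C(C)C)CC1
F3 | step 3 | trimethyl({1-[(2S,5R)-2-ethenyl-2-methyl-5-(propan-2-yl)-5-(trimethylsilyloxy)cyclopentylidene]-3-methylidenepent-4-en-1-yl}oxy)silane | C=C[C@]1(C)CC[C@@](O[Si](C)(C)C)(C(C)C)C1=C(O[Si](C)(C)C)CC(=C)C=C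
F4 | step 7 | O,O-isopropylidene acetal (acetonide) of diol 15 | C=C[C@]1(C)CC[C@@]2(OC(C)(C)O[C@H](CC(=C)C=C)[C@H]12)C(C)C
F5 | step 7 | O,O-isopropylidene acetal (acetonide) of ring diene diol 16 | C=C1C=C[C@]2(C)CC[C@]3(C(C)C)OC(C)(C)O[C@H](C1)[C@H]23
F6 | step 9 | (3R,3aS,4R,8aS)-3-hydroxy-8a-methyl-6-oxo-3-(propan-2-yl)-1,2,3,3a,4,5,6,8a-octahydroazulen-4-yl 4-(acetyloxy)benzoate | O=C1C=C[C@]2(C)CC[C@@](O)(C(C)C)[C@@H]2[C@H](OC(=O)c3ccc(OC(C)=O)cc3)C1
F7 | step 9 | (3R,3aS,4R,8aS)-3,6-dihydroxy-6,8a-dimethyl-3-(propan-2-yl)-1,2,3,3a,4,5,6,8a-octahydroazulen-4-yl 4-(acetyloxy)benzoate (C6 epimers) | CC1(O)C=C[C@]2(C)CC[C@@](O)(C(C)C)[C@@H]2[C@H](OC(=O)c3ccc(OC(C)=O)cc3)C1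
F8 | step 9 | (3R,3aS,4R,8aR)-3-hydroxy-6,8a-dimethyl-8-oxo-3-(propan-2-yl)-1,2,3,3a,4,5,8,8a-octahydroazulen-4-yl 4-(acetyloxy)benzoate | CC1=CC(=O)[C@]2(C)CC[C@@](O)(C(C)C)[C@@H]2[C@H](OC(=O)c3ccc(OC(C)=O)cc3)C1
F9 | step 9 | (3R,3aS,4R,8R,8aR)-3,8-dihydroxy-6,8a-dimethyl-3-(propan-2-yl)-1,2,3,3a,4,5,8,8a-octahydroazulen-4-yl 4-(acetyloxy)benzoate | CC1=C[C@@H](O)[C@]2(C)CC[C@@](O)(C(C)C)[C@@H]2[C@H](OC(=O)c3ccc(OC(C)=O)cc3)C1
F10 | step 9 | (3R,3aS,4R,8R,8aR)-3-hydroxy-6,8a-dimethyl-8-{[(2E)-2-methylbut-2-enoyl]oxy}-3-(propan-2-yl)-1,2,3,3a,4,5,8,8a-octahydroazulen-4-yl 4-(acetyloxy)benzoate | C/C=C(\C)C(=O)O[C@@H]1C=C(C)C[C@@H](OC(=O)c2ccc(OC(C)=O)cc2)[C@@H]2[C@@]1(C)CC[C@@]2(O)C(C)C
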